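**Plan**

1. Retrosynthesis (cembrane numbering: C1/C14 = lactone β/γ-carbons, C15 = α-carbon, C16 = carbonyl, C17 = exo-methylene). After PMB removal, C15–C16 and C1–C14 are cut in one retro-step, which opens the lactone and the 14-membered ring together to the acyclic allenyl aldehyde 25 and CO2.
2. Enabling feature: in the butanolide ring C14–O–C16(=O)–C15(=C17)–C1, the unit C17=C15–C1(H) is a terminal-allene retron and C14–O an aldehyde retron. C1–C14 is the only bond the lactone shares with the carbocycle, so one allene/CO2/aldehyde coupling on nickel makes both rings.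
3. Further cuts: the allene (C15=C17) to a terminal alkyne plus formaldehyde; the C3–C4 epoxide to the E-alkene; the C6=C7 Z-alkene (Wittig) to aldehyde 9 (C7–C14, from (S)-citronellal) and phosphonium salt 17 (C1–C6 and C15, from prenyl bromide and a silylacetylene).
4. Forward: the chain is joined at C6=C7, then the epoxide, the allene and the aldehyde are installed. The carbocycle and the lactone arise together in step 18; only the PMB ether is removed afterwards.
5. Stereochemistry: C12 from (S)-citronellal; C13 by L-proline aminoxylation; C8 by Sharpless epoxidation and hydride opening; C3/C4 by Shi epoxidation; C1 and C14 in the key step, relayed from C13 (aldehyde face) and from the allyl-nickel geometry (syn, cis-lactone).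

Key step: step 18

Remark: compounds 5–9 and 19 are carried as mixtures of epimers at the acetal carbon; this centre disappears in step 13.

**Route**

Step 1
Reactants: 1 (S)-citronellal
Product: 3 (2R,3S)-3,7-dimethyl-2-[(phenylamino)oxy]oct-6-en-1-ol, via α-aminoxy aldehyde 2 (not isolated)
Conditions: PhNO, L-proline (20 mol %), CHCl3, 4 °C; then NaBH4, EtOH, 0 °C
Reagents that add atoms: nitrosobenzene, O=Nc1ccccc1
Why: Proline-catalysed α-aminoxylation (enamine catalysis) should set C13 (R) under catalyst control, C12 coming unchanged from 1, and the in situ borohydride reduction secures the labile α-oxy aldehyde.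

Step 2
Reactants: 3 (2R,3S)-3,7-dimethyl-2-[(phenylamino)oxy]oct-6-en-1-ol
Product: 4 (2R,3S)-3,7-dimethyloct-6-ene-1,2-diol
Conditions: Zn, AcOH, EtOH, rt
Reagents that add atoms: none
Why: Reductive N–O cleavage with zinc/acetic acid frees the secondary hydroxyl without touching a stereocentre or the alkene.

Step 3
Reactants: 4 (2R,3S)-3,7-dimethyloct-6-ene-1,2-diol
Product: 5 (4R)-2-(4-methoxyphenyl)-4-[(2S)-6-methylhept-5-en-2-yl]-1,3-dioxolane (acetal epimers)
Conditions: 4-MeOC6H4CH(OMe)2, PPTS (cat.), CH2Cl2, rt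
Reagents that add atoms: 4-methoxybenzaldehyde dimethyl acetal, COC(OC)c1ccc(OC)cc1
Why: Transacetalisation protects both hydroxyls in one group that later delivers the C13 PMB ether and the free C14 alcohol.

Step 4
Reactants: 5 (4R)-2-(4-methoxyphenyl)-4-[(2S)-6-methylhept-5-en-2-yl]-1,3-dioxolane
Product: 6 (2E,6S)-6-[(4R)-2-(4-methoxyphenyl)-1,3-dioxolan-4-yl]-2-methylhept-2-en-1-ol
Conditions: SeO2 (0.3 equiv), t-BuOOH, salicylic acid (cat.), CH2Cl2, rt
Reagents that add atoms: tert-butyl hydroperoxide, CC(C)(C)OO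
Why: Selenium dioxide allylic oxidation (ene reaction, then [2,3]-shift) should hydroxylate the E-methyl group of the trisubstituted alkene, which becomes C7.

Step 5
Reactants: 6 (2E,6S)-6-[(4R)-2-(4-methoxyphenyl)-1,3-dioxolan-4-yl]-2-methylhept-2-en-1-ol
Product: 7 [(2R,3R)-3-{(3S)-3-[(4R)-2-(4-methoxyphenyl)-1,3-dioxolan-4-yl]butyl}-2-methyloxiran-2-yl]methanol
Conditions: Ti(OiPr)4, diethyl D-(−)-tartrate, t-BuOOH, 4 Å MS, CH2Cl2, −20 °C
Reagents that add atoms: tert-butyl hydroperoxide, CC(C)(C)OO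
Why: Sharpless asymmetric epoxidation of the E-2-methyl allylic alcohol; the D-tartrate catalyst should deliver oxygen to the face that gives the (2R,3R)-epoxide, which fixes the C8–O bond by reagent control.

Step 6
Reactants: 7 [(2R,3R)-3-{(3S)-3-[(4R)-2-(4-methoxyphenyl)-1,3-dioxolan-4-yl]butyl}-2-methyloxiran-2-yl]methanol
Product: 8 (2S,6S)-6-[(4R)-2-(4-methoxyphenyl)-1,3-dioxolan-4-yl]-2-methylheptane-1,2-diol
Conditions: LiAlH4, THF, 0 °C to rt
Reagents that add atoms: none
Why: Hydride opening of the 2,3-epoxy alcohol at the secondary C3 (C2 is fully substituted) leaves the tertiary C–O bond intact and so gives the (S)-tertiary carbinol C8.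

Step 7
Reactants: 8 (2S,6S)-6-[(4R)-2-(4-methoxyphenyl)-1,3-dioxolan-4-yl]-2-methylheptane-1,2-diol
Product: 9 (2S,6S)-2-hydroxy-6-[(4R)-2-(4-methoxyphenyl)-1,3-dioxolan-4-yl]-2-methylheptanal
Conditions: TEMPO (cat.), PhI(OAc)2, CH2Cl2, rt
Reagents that add atoms: none
Why: Oxoammonium (TEMPO) oxidation takes the primary alcohol to the aldehyde; the tertiary hydroxyl cannot be oxidised and the α-carbon carries no hydrogen to epimerise.

Step 8
Reactants: 10 ethynyltriisopropylsilane; 11 prenyl bromide (1-bromo-3-methylbut-2-ene)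
Product: 12 triisopropyl(5-methylhex-4-en-1-yn-1-yl)silane
Conditions: EtMgBr, THF, 50 °C; then CuCl (10 mol %), 11, 60 °C
Reagents that add atoms: none
Why: Copper-catalysed alkynyl Grignard substitution of the allylic bromide at its primary terminus (SN2) gives the skipped enyne.

Step 9
Reactants: 12 triisopropyl(5-methylhex-4-en-1-yn-1-yl)silane
Product: 13 (2E)-2-methyl-6-(triisopropylsilyl)hex-2-en-5-yn-1-ol
Conditions: SeO2 (0.3 equiv), t-BuOOH, salicylic acid (cat.), CH2Cl2, rt
Reagents that add atoms: tert-butyl hydroperoxide, CC(C)(C)OO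
Why: Selenium dioxide allylic oxidation at the more substituted alkene terminus should hydroxylate the E-methyl group (future C5) and fix the E-geometry of the C3=C4 alkene.

Step 10
Reactants: 13 (2E)-2-methyl-6-(triisopropylsilyl)hex-2-en-5-yn-1-ol
Product: 14 [(4E)-6-bromo-5-methylhex-4-en-1-yn-1-yl]triisopropylsilane
Conditions: CBr4, PPh3, CH2Cl2, 0 °C
Reagents that add atoms: carbon tetrabromide, BrC(Br)(Br)Br
Why: Appel bromination converts the primary allylic alcohol to the bromide without allylic transposition.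

Step 11
Reactants: 14 [(4E)-6-bromo-5-methylhex-4-en-1-yn-1-yl]triisopropylsilane; 15 methyltriphenylphosphonium bromide
Product: 17 [(3E)-3-methyl-7-(triisopropylsilyl)hept-3-en-6-yn-1-yl]triphenylphosphonium bromide, via methylenetriphenylphosphorane 16 (not isolated)
Conditions: 15, n-BuLi, THF, 0 °C; then 14, −78 °C to rt
Reagents that add atoms: none
Why: C-Alkylation of the methylene ylide by the allylic bromide (ylide homologation) adds C6 and gives the homoallylic phosphonium salt directly.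

Step 12
Reactants: 17 [(3E)-3-methyl-7-(triisopropylsilyl)hept-3-en-6-yn-1-yl]triphenylphosphonium bromide; 9 (2S,6S)-2-hydroxy-6-[(4R)-2-(4-methoxyphenyl)-1,3-dioxolan-4-yl]-2-methylheptanal
Product: 19 (2S,6S,7Z,10E)-2-[(4R)-2-(4-methoxyphenyl)-1,3-dioxolan-4-yl]-6,10-dimethyl-14-(triisopropylsilyl)tetradeca-7,10-dien-13-yn-6-ol, via phosphorus ylide 18 (not isolated)
Conditions: 17 (2.2 equiv), NaHMDS (2.1 equiv), THF, −78 °C; then 9, −78 °C to rt
Reagents that add atoms: none
Why: Wittig olefination with a non-stabilised ylide under salt-free conditions should give the C6=C7 Z-alkene (kinetic cis-oxaphosphetane); the excess ylide takes up the tertiary hydroxyl proton.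

Step 13
Reactants: 19 (2S,6S,7Z,10E)-2-[(4R)-2-(4-methoxyphenyl)-1,3-dioxolan-4-yl]-6,10-dimethyl-14-(triisopropylsilyl)tetradeca-7,10-dien-13-yn-6-ol
Product: 20 (2R,3S,7S,8Z,11E)-2-[(4-methoxybenzyl)oxy]-3,7,11-trimethyl-15-(triisopropylsilyl)pentadeca-8,11-dien-14-yne-1,7-diol
Conditions: DIBAL-H (5 equiv), CH2Cl2, −78 to 0 °C
Reagents that add atoms: none
Why: Reductive opening of the p-methoxybenzylidene acetal; aluminium binds the less hindered primary oxygen, so the PMB ether should end on the secondary C13 oxygen and the primary alcohol is freed.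

Step 14
Reactants: 20 (2R,3S,7S,8Z,11E)-2-[(4-methoxybenzyl)oxy]-3,7,11-trimethyl-15-(triisopropylsilyl)pentadeca-8,11-dien-14-yne-1,7-diol
Product: 21 (2R,3S,7S,8Z)-2-[(4-methoxybenzyl)oxy]-3,7-dimethyl-10-{(2R,3R)-2-methyl-3-[3-(triisopropylsilyl)prop-2-yn-1-yl]oxiran-2-yl}dec-8-ene-1,7-diol
Conditions: D-fructose-derived Shi ketone (0.3 equiv), Oxone, K2CO3, Bu4NHSO4, MeCN/DMM/aq. Na2B4O7–Na2EDTA, 0 °C
Reagents that add atoms: potassium peroxymonosulfate (Oxone), [K+].[O-]S(=O)(=O)OO
Why: Shi epoxidation (chiral dioxirane, spiro transition state) should give the (R,R)-epoxide of the E-trisubstituted alkene by reagent control; this alkene is far more reactive than the cis-disubstituted alkene and the alkyne.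

Step 15
Reactants: 21 (2R,3S,7S,8Z)-2-[(4-methoxybenzyl)oxy]-3,7-dimethyl-10-{(2R,3R)-2-methyl-3-[3-(triisopropylsilyl)prop-2-yn-1-yl]oxiran-2-yl}dec-8-ene-1,7-diol
Product: 22 (2R,3S,7S,8Z)-2-[(4-methoxybenzyl)oxy]-3,7-dimethyl-10-[(2R,3R)-2-methyl-3-(prop-2-yn-1-yl)oxiran-2-yl]dec-8-ene-1,7-diol
Conditions: TBAF, THF, 0 °C
Reagents that add atoms: none
Why: Fluoride cleaves the alkynyl C–Si bond; the epoxide, the PMB ether and both hydroxyls are inert.

Step 16
Reactants: 22 (2R,3S,7S,8Z)-2-[(4-methoxybenzyl)oxy]-3,7-dimethyl-10-[(2R,3R)-2-methyl-3-(prop-2-yn-1-yl)oxiran-2-yl]dec-8-ene-1,7-diol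
Product: 24 (2R,3S,7S,8Z)-10-[(2R,3R)-3-(buta-2,3-dien-1-yl)-2-methyloxiran-2-yl]-2-[(4-methoxybenzyl)oxy]-3,7-dimethyldec-8-ene-1,7-diol, via propargylic amine 23 (not isolated)
Conditions: (CH2O)n, CuBr (0.5 equiv), i-Pr2NH, 1,4-dioxane, 100 °C
Reagents that add atoms: formaldehyde (as paraformaldehyde), C=O
Why: Crabbé homologation (Mannich reaction of the terminal alkyne, then copper-mediated 1,5-hydride transfer and loss of the imine) converts the alkyne into the terminal allene and adds C17.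

Step 17
Reactants: 24 (2R,3S,7S,8Z)-10-[(2R,3R)-3-(buta-2,3-dien-1-yl)-2-methyloxiran-2-yl]-2-[(4-methoxybenzyl)oxy]-3,7-dimethyldec-8-ene-1,7-diol
Product: 25 (2R,3S,7S,8Z)-10-[(2R,3R)-3-(buta-2,3-dien-1-yl)-2-methyloxiran-2-yl]-7-hydroxy-2-[(4-methoxybenzyl)oxy]-3,7-dimethyldec-8-enal
Conditions: Dess–Martin periodinane, NaHCO3, CH2Cl2, 0 °C
Reagents that add atoms: none
Why: Buffered Dess–Martin oxidation gives the α-alkoxy aldehyde without acid or base strong enough to open the epoxide or epimerise C13; the tertiary alcohol and the allene are inert.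

Step 18
Reactants: 25 (2R,3S,7S,8Z)-10-[(2R,3R)-3-(buta-2,3-dien-1-yl)-2-methyloxiran-2-yl]-7-hydroxy-2-[(4-methoxybenzyl)oxy]-3,7-dimethyldec-8-enal
Product: 28 (1S,3R,4R,6Z,8S,12S,13R,14R)-3,4-epoxy-8-hydroxy-13-[(4-methoxybenzyl)oxy]cembra-6,15(17)-dien-16,14-olide, via η3-allyl nickelalactone 26 (not isolated), via seco hydroxy acid 27 (not isolated)
Conditions: Ni(cod)2 (1.2 equiv), DBU (2.5 equiv), CO2 (1 atm), THF, 0 °C, slow addition of 25 (final 2 mM), then rt; aq. NH4Cl/citrate (pH 5); then EDC·HCl, DMAP (cat.), CH2Cl2, 0 °C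
Reagents that add atoms: carbon dioxide, O=C=O
Why: Proposed new method: Ni(0)/DBU should take up CO2 at the terminal C15=C17 π-bond of the allene (oxidative cyclization, new C15–C16 bond) to give the η3-allyl nickelalactone 26, whose allyl unit then adds through C1 to the tethered C14 aldehyde in a six-membered chair (new C1–C14 bond), and the hydroxy acid 27 freed on work-up is lactonised by the carbodiimide. The closest known reaction type is the nickel(0)-mediated sequential addition of CO2 and an aldehyde to a terminal allene, known intermolecularly, and the allyl-metal (Nozaki–Hiyama–Kishi type) ring closure of 14-membered cembranoid seco-aldehydes; the intramolecular, ring-forming combination is new. The 14-membered carbocycle closes by intramolecular allyl-metal addition to the aldehyde (closed SE2′ transition state) after a bimolecular CO2 uptake that does not depend on ring size, and the butanolide closes by 5-exo-trig acyl substitution of O14 at C16. C1 and C14 form together: nickel engages the terminal π-bond on the side away from the C2 chain, which puts that chain anti on the η3-allyl (Z-crotyl type) and so should give the C1/C14 syn relationship of the cis-fused lactone through the chair, while C13 selects the aldehyde face. The step needs carboxylation at C15 with allyl transfer from C1 (secured by the η3-allyl stabilisation of 26 and the usual reaction of allyl metals at the substituted terminus), 1,2-syn induction from C13 (intended through chelation of the aldehyde oxygen and the small PMB ether oxygen on nickel(II), attack anti to the C12 branch) and ring closure over oligomerisation (slow addition, 2 mM).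

Step 19
Reactants: 28 (1S,3R,4R,6Z,8S,12S,13R,14R)-3,4-epoxy-8-hydroxy-13-[(4-methoxybenzyl)oxy]cembra-6,15(17)-dien-16,14-olide
Product: 29 (1S,3R,4R,6Z,8S,12S,13R,14R)-3,4-epoxy-8,13-dihydroxycembra-6,15(17)-dien-16,14-olide (CNP0304380.1)
Conditions: DDQ, CH2Cl2/pH 7 phosphate buffer, 0 °C
Reagents that add atoms: none
Why: Oxidative PMB ether cleavage with DDQ under neutral conditions should spare the epoxide, the tertiary allylic alcohol and the α-methylene lactone.

**Compound list**

1 | (S)-citronellal, (3S)-3,7-dimethyloct-6-enal | O=CC[C@@H](C)CCC=C(C)C | starting material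
2 | (2R,3S)-3,7-dimethyl-2-[(phenylamino)oxy]oct-6-enal (not isolated) | O=C[C@H](ONc1ccccc1)[C@@H](C)CCC=C(C)C | intermediate
3 | (2R,3S)-3,7-dimethyl-2-[(phenylamino)oxy]oct-6-en-1-ol | OC[C@H](ONc1ccccc1)[C@@H](C)CCC=C(C)C | intermediate
4 | (2R,3S)-3,7-dimethyloct-6-ene-1,2-diol | OC[C@H](O)[C@@H](C)CCC=C(C)C | intermediate
5 | (4R)-2-(4-methoxyphenyl)-4-[(2S)-6-methylhept-5-en-2-yl]-1,3-dioxolane (acetal epimers) | COc1ccc(cc1)C1OC[C@H](O1)[C@@H](C)CCC=C(C)C | intermediate
6 | (2E,6S)-6-[(4R)-2-(4-methoxyphenyl)-1,3-dioxolan-4-yl]-2-methylhept-2-en-1-ol | COc1ccc(cc1)C1OC[C@H](O1)[C@@H](C)CC/C=C(\C)CO | intermediate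
7 | [(2R,3R)-3-{(3S)-3-[(4R)-2-(4-methoxyphenyl)-1,3-dioxolan-4-yl]butyl}-2-methyloxiran-2-yl]methanol | COc1ccc(cc1)C1OC[C@H](O1)[C@@H](C)CC[C@H]1O[C@]1(C)CO | intermediate
8 | (2S,6S)-6-[(4R)-2-(4-methoxyphenyl)-1,3-dioxolan-4-yl]-2-methylheptane-1,2-diol | COc1ccc(cc1)C1OC[C@H](O1)[C@@H](C)CCC[C@](C)(O)CO | intermediate
9 | (2S,6S)-2-hydroxy-6-[(4R)-2-(4-methoxyphenyl)-1,3-dioxolan-4-yl]-2-methylheptanal | COc1ccc(cc1)C1OC[C@H](O1)[C@@H](C)CCC[C@](C)(O)C=O | intermediate
10 | ethynyltriisopropylsilane | C#C[Si](C(C)C)(C(C)C)C(C)C | starting material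
11 | prenyl bromide, 1-bromo-3-methylbut-2-ene | CC(C)=CCBr | starting material
12 | triisopropyl(5-methylhex-4-en-1-yn-1-yl)silane | CC(C)=CCC#C[Si](C(C)C)(C(C)C)C(C)C | intermediate
13 | (2E)-2-methyl-6-(triisopropylsilyl)hex-2-en-5-yn-1-ol | OC/C(C)=C/CC#C[Si](C(C)C)(C(C)C)C(C)C | intermediate
14 | [(4E)-6-bromo-5-methylhex-4-en-1-yn-1-yl]triisopropylsilane | BrC/C(C)=C/CC#C[Si](C(C)C)(C(C)C)C(C)C | intermediate
15 | methyltriphenylphosphonium bromide | C[P+](c1ccccc1)(c1ccccc1)c1ccccc1.[Br-] | starting material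
16 | methylenetriphenylphosphorane (not isolated) | C=P(c1ccccc1)(c1ccccc1)c1ccccc1 | intermediate
17 | [(3E)-3-methyl-7-(triisopropylsilyl)hept-3-en-6-yn-1-yl]triphenylphosphonium bromide | [Br-].c1ccc(cc1)[P+](c1ccccc1)(c1ccccc1)CC/C(C)=C/CC#C[Si](C(C)C)(C(C)C)C(C)C | intermediate
18 | ylide of 17, [(3E)-3-methyl-7-(triisopropylsilyl)hept-3-en-6-yn-1-ylidene]triphenylphosphorane (not isolated) | c1ccc(cc1)P(c1ccccc1)(c1ccccc1)=CC/C(C)=C/CC#C[Si](C(C)C)(C(C)C)C(C)C | intermediate
19 | (2S,6S,7Z,10E)-2-[(4R)-2-(4-methoxyphenyl)-1,3-dioxolan-4-yl]-6,10-dimethyl-14-(triisopropylsilyl)tetradeca-7,10-dien-13-yn-6-ol | COc1ccc(cc1)C1OC[C@H](O1)[C@@H](C)CCC[C@](C)(O)/C=C\C/C(C)=C/CC#C[Si](C(C)C)(C(C)C)C(C)C | intermediate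
20 | (2R,3S,7S,8Z,11E)-2-[(4-methoxybenzyl)oxy]-3,7,11-trimethyl-15-(triisopropylsilyl)pentadeca-8,11-dien-14-yne-1,7-diol | OC[C@H](OCc1ccc(OC)cc1)[C@@H](C)CCC[C@](C)(O)/C=C\C/C(C)=C/CC#C[Si](C(C)C)(C(C)C)C(C)C | intermediate
21 | (2R,3S,7S,8Z)-2-[(4-methoxybenzyl)oxy]-3,7-dimethyl-10-{(2R,3R)-2-methyl-3-[3-(triisopropylsilyl)prop-2-yn-1-yl]oxiran-2-yl}dec-8-ene-1,7-diol | OC[C@H](OCc1ccc(OC)cc1)[C@@H](C)CCC[C@](C)(O)/C=C\C[C@@]1(C)O[C@@H]1CC#C[Si](C(C)C)(C(C)C)C(C)C | intermediate
22 | (2R,3S,7S,8Z)-2-[(4-methoxybenzyl)oxy]-3,7-dimethyl-10-[(2R,3R)-2-methyl-3-(prop-2-yn-1-yl)oxiran-2-yl]dec-8-ene-1,7-diol | OC[C@H](OCc1ccc(OC)cc1)[C@@H](C)CCC[C@](C)(O)/C=C\C[C@@]1(C)O[C@@H]1CC#C | intermediate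
23 | Mannich base of 22, the 4-(diisopropylamino)but-2-yn-1-yl analogue (not isolated) | OC[C@H](OCc1ccc(OC)cc1)[C@@H](C)CCC[C@](C)(O)/C=C\C[C@@]1(C)O[C@@H]1CC#CCN(C(C)C)C(C)C | intermediate
24 | (2R,3S,7S,8Z)-10-[(2R,3R)-3-(buta-2,3-dien-1-yl)-2-methyloxiran-2-yl]-2-[(4-methoxybenzyl)oxy]-3,7-dimethyldec-8-ene-1,7-diol | OC[C@H](OCc1ccc(OC)cc1)[C@@H](C)CCC[C@](C)(O)/C=C\C[C@@]1(C)O[C@@H]1CC=C=C | intermediate
25 | (2R,3S,7S,8Z)-10-[(2R,3R)-3-(buta-2,3-dien-1-yl)-2-methyloxiran-2-yl]-7-hydroxy-2-[(4-methoxybenzyl)oxy]-3,7-dimethyldec-8-enal | O=C[C@H](OCc1ccc(OC)cc1)[C@@H](C)CCC[C@](C)(O)/C=C\C[C@@]1(C)O[C@@H]1CC=C=C | intermediate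
26 | η3-allyl nickelalactone from 25 and CO2, drawn as the η1-allyl oxanickelacyclopentanone with the C2 chain cis to CH2–Ni; DBU ligands omitted (not isolated) | O=C[C@H](OCc1ccc(OC)cc1)[C@@H](C)CCC[C@](C)(O)/C=C\C[C@@]1(C)O[C@@H]1C/C=C1\C[Ni]OC1=O | intermediate
27 | (1S,3R,4R,6Z,8S,12S,13R,14R)-3,4-epoxy-8,14-dihydroxy-13-[(4-methoxybenzyl)oxy]cembra-6,15(17)-dien-16-oic acid (not isolated) | O[C@H]1[C@H](OCc2ccc(OC)cc2)[C@@H](C)CCC[C@](C)(O)/C=C\C[C@@]2(C)O[C@@H]2C[C@H]1C(=C)C(=O)O | intermediate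
28 | (1S,3R,4R,6Z,8S,12S,13R,14R)-3,4-epoxy-8-hydroxy-13-[(4-methoxybenzyl)oxy]cembra-6,15(17)-dien-16,14-olide | C=C1C(=O)O[C@H]2[C@H](OCc3ccc(OC)cc3)[C@@H](C)CCC[C@](C)(O)/C=C\C[C@@]3(C)O[C@@H]3C[C@@H]12 | intermediate
29 | (1S,3R,4R,6Z,8S,12S,13R,14R)-3,4-epoxy-8,13-dihydroxycembra-6,15(17)-dien-16,14-olide, CNP0304380.1 | C=C1C(=O)O[C@H]2[C@H](O)[C@@H](C)CCC[C@](C)(O)/C=C\C[C@@]3(C)O[C@@H]3C[C@@H]12 | target

**Step count and risks**

Total: 19 steps. Longest linear sequence: 15 steps (steps 1–7, then 12–19); the side branch to 17 is steps 8–11.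

Steps most likely to fail:

1. Step 18 (Proposed new method). Possible failures: intermolecular allyl transfer (oligomerisation) instead of ring closure; C–C bond formation at the wrong allene terminus; direct nickel-mediated aldehyde–allene coupling without CO2 uptake; addition to the wrong aldehyde face (Felkin instead of chelate sense); base-induced epimerisation at C13.

2. Step 16. Possible failure: copper- and heat-promoted opening of the trisubstituted epoxide, by the C8 hydroxyl held close across the Z-alkene or by the amine, during the homologation. Fallback that forms the allene before the epoxide exists: set out from 20. Desilylation (TBAF, THF) gives the terminal alkyne F1; Crabbé homologation under the conditions of step 16 gives the allene F2; Shi epoxidation under the conditions of step 14, where the terminal allene is less nucleophilic than the trisubstituted alkene, comes back to the route at 24.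

3. Step 12. Possible failure: poor Z-selectivity, or loss of the aldehyde through alkoxide-induced α-ketol rearrangement caused by the free tertiary α-hydroxyl under the basic ylide conditions. Fallback that makes C6=C7 by alkyne semi-reduction: set out from 9 and use 14. Ohira–Bestmann homologation (dimethyl (1-diazo-2-oxopropyl)phosphonate, K2CO3, MeOH) gives the tertiary propargylic alcohol F3. Copper-mediated coupling with the allylic bromide 14 (CuI, Cs2CO3, NaI, DMF, rt) gives the skipped enediyne F4. Lindlar semi-hydrogenation (H2, Pd/CaCO3/Pb, quinoline, EtOAc), which leaves the hindered silylalkyne alone, comes back to the route at 19.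

Further compounds
F1 | step 16 | (2R,3S,7S,8Z,11E)-2-[(4-methoxybenzyl)oxy]-3,7,11-trimethylpentadeca-8,11-dien-14-yne-1,7-diol | OC[C@H](OCc1ccc(OC)cc1)[C@@H](C)CCC[C@](C)(O)/C=C\C/C(C)=C/CC#C
F2 | step 16 | (2R,3S,7S,8Z,11E)-2-[(4-methoxybenzyl)oxy]-3,7,11-trimethylhexadeca-8,11,14,15-tetraene-1,7-diol | OC[C@H](OCc1ccc(OC)cc1)[C@@H](C)CCC[C@](C)(O)/C=C\C/C(C)=C/CC=C=C
F3 | step 12 | (3S,7S)-7-[(4R)-2-(4-methoxyphenyl)-1,3-dioxolan-4-yl]-3-methyloct-1-yn-3-ol | COc1ccc(cc1)C1OC[C@H](O1)[C@@H](C)CCC[C@](C)(O)C#C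
F4 | step 12 | (2S,6S,10E)-2-[(4R)-2-(4-methoxyphenyl)-1,3-dioxolan-4-yl]-6,10-dimethyl-14-(triisopropylsilyl)tetradec-10-ene-7,13-diyn-6-ol | COc1ccc(cc1)C1OC[C@H](O1)[C@@H](C)CCC[C@](C)(O)C#CC/C(C)=C/CC#C[Si](C(C)C)(C(C)C)C(C)C
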